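**Plan**

- Rings are lettered A to E in SMILES order (A = terminal benzene-1,3,5-triol, E = terminal 3,4,5-trihydroxyphenoxy).
- Enabling feature: in ring A the carbon C2 that carries the ether oxygen to ring B lies between the hydroxylated carbons C1 and C3, and C5 is hydroxylated as well. Ring A is therefore the tris-enol of a 2-aryloxycyclohexane-1,3,5-trione, a cyclised triketide.
- Retrosynthetic cuts: (i) the ten O–CH3 bonds on rings B to E; (ii) the ring A C2–C1 bond, opening ring A to a methyl 6-aryloxy-3,5-dioxohexanoate; (iii) the C4–C5 bond of that chain (acetoacetate dianion plus aryloxyacetyl Weinreb amide) and its O–CH2 bond; (iv) the B–C, C–D and D–E ether C–O bonds, each on the side of a bromobenzaldehyde whose formyl group is the latent next phenol oxygen.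
- Forward order: ring E phenol, then D, C and B by three Ullmann / Baeyer–Villiger pairs; then the two-carbon and four-carbon units; ring A is closed last from the open chain; global demethylation ends the route.
- Stereochemistry: none arises; the target has no stereocentre.

Key step: step 9

Assumption: the target has no stereocentre and no configurationally stable axis, so it is one achiral compound and no enantiocontrol is needed; 3-bromo-4,5-dimethoxybenzaldehyde, 2-bromo-3,4,5-trimethoxybenzaldehyde and 4-bromo-3,5-dimethoxybenzaldehyde are taken as catalogue compounds.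

**Route**

Step 1
Reactants: 1 3,4,5-trimethoxyphenol; 2 3-bromo-4,5-dimethoxybenzaldehyde
Product: 3 D–E aldehyde 3,4-dimethoxy-5-(3,4,5-trimethoxyphenoxy)benzaldehyde
Conditions: CuI (10 mol%), N,N-dimethylglycine·HCl (30 mol%), Cs2CO3, 1,4-dioxane, 100 °C
Reagents that add atoms: none
Why: Ligand-accelerated Ullmann diaryl ether synthesis should join the unhindered, electron-rich phenoxide to an aryl bromide that has only one ortho-methoxy group, and the non-enolisable aldehyde tolerates carbonate base.

Step 2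
Reactants: 3 D–E aldehyde
Product: 5 D–E phenol 3,4-dimethoxy-5-(3,4,5-trimethoxyphenoxy)phenol, via D–E aryl formate 4 (not isolated)
Conditions: mCPBA, CH2Cl2, 0 °C to rt; then K2CO3 (cat.), MeOH, rt
Reagents that add atoms: mCPBA, OOC(=O)c1cccc(Cl)c1
Why: Baeyer–Villiger oxidation (Dakin-type) should proceed with migration of the aryl group, which carries a para-methoxy donor, in preference to hydrogen, and the aryl formate is cleaved by mild methanolysis.

Step 3
Reactants: 5 D–E phenol; 6 2-bromo-3,4,5-trimethoxybenzaldehyde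
Product: 7 C–D–E aldehyde 2-[3,4-dimethoxy-5-(3,4,5-trimethoxyphenoxy)phenoxy]-3,4,5-trimethoxybenzaldehyde
Conditions: CuI (10 mol%), N,N-dimethylglycine·HCl (30 mol%), Cs2CO3, 1,4-dioxane, 100 °C
Reagents that add atoms: none
Why: Ullmann ether synthesis in which the ortho-formyl group activates the C–Br bond and the phenol has two free ortho positions, so the ether flanked by methoxy and formyl should form readily.

Step 4
Reactants: 7 C–D–E aldehyde
Product: 9 C–D–E phenol 2-[3,4-dimethoxy-5-(3,4,5-trimethoxyphenoxy)phenoxy]-3,4,5-trimethoxyphenol, via C–D–E aryl formate 8 (not isolated)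
Conditions: mCPBA, CH2Cl2, 0 °C to rt; then K2CO3 (cat.), MeOH, rt
Reagents that add atoms: mCPBA, OOC(=O)c1cccc(Cl)c1
Why: Baeyer–Villiger oxidation (Dakin-type) is favoured by the ortho-aryloxy and para-methoxy donors on the migrating ring, and methanolysis of the formate gives the phenol.

Step 5
Reactants: 9 C–D–E phenol; 10 4-bromo-3,5-dimethoxybenzaldehyde
Product: 11 B–C–D–E aldehyde 4-{2-[3,4-dimethoxy-5-(3,4,5-trimethoxyphenoxy)phenoxy]-3,4,5-trimethoxyphenoxy}-3,5-dimethoxybenzaldehyde
Conditions: CuI (20 mol%), picolinic acid (40 mol%), K3PO4, DMSO, 100 °C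
Reagents that add atoms: none
Why: Ullmann coupling under the picolinic acid conditions developed for hindered diaryl ethers pairs an electron-rich phenoxide with a bromide activated by its para-formyl group, the polarity-matched way to form this tri-ortho-substituted ether.

Step 6
Reactants: 11 B–C–D–E aldehyde
Product: 13 B–C–D–E phenol 4-{2-[3,4-dimethoxy-5-(3,4,5-trimethoxyphenoxy)phenoxy]-3,4,5-trimethoxyphenoxy}-3,5-dimethoxyphenol, via B–C–D–E aryl formate 12 (not isolated)
Conditions: mCPBA, CH2Cl2, 0 °C to rt; then K2CO3 (cat.), MeOH, rt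
Reagents that add atoms: mCPBA, OOC(=O)c1cccc(Cl)c1
Why: Baeyer–Villiger oxidation (Dakin-type) of a 4-aryloxy-3,5-dimethoxybenzaldehyde follows the known behaviour of 3,4,5-trialkoxybenzaldehydes, with the para oxygen donor directing aryl migration.

Step 7
Reactants: 13 B–C–D–E phenol; 14 2-chloro-N-methoxy-N-methylacetamide
Product: 15 Weinreb amide 2-(4-{2-[3,4-dimethoxy-5-(3,4,5-trimethoxyphenoxy)phenoxy]-3,4,5-trimethoxyphenoxy}-3,5-dimethoxyphenoxy)-N-methoxy-N-methylacetamide
Conditions: K2CO3, NaI (cat.), DMF, 60 °C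
Reagents that add atoms: none
Why: Williamson ether synthesis of an unhindered phenoxide with an α-chloro amide under iodide catalysis is reliable and puts the future ring A oxygen in place by a simple SN2 step.

Step 8
Reactants: 15 Weinreb amide; 16 methyl acetoacetate
Product: 17 methyl 6-(4-{2-[3,4-dimethoxy-5-(3,4,5-trimethoxyphenoxy)phenoxy]-3,4,5-trimethoxyphenoxy}-3,5-dimethoxyphenoxy)-3,5-dioxohexanoate
Conditions: 16 (3 equiv), LDA (6 equiv), THF, 0 °C; then 15, −78 to 0 °C; cold dil. HCl to pH 4
Reagents that add atoms: none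
Why: γ-Acylation of the acetoacetate dianion by a Weinreb amide should stop at the ketone stage through the chelated tetrahedral intermediate, and excess dianion compensates for proton transfer to the more acidic diketo ester.

Step 9
Reactants: 17 methyl 6-aryloxy-3,5-dioxohexanoate
Product: 19 pentamer with free ring A 2-(4-{2-[3,4-dimethoxy-5-(3,4,5-trimethoxyphenoxy)phenoxy]-3,4,5-trimethoxyphenoxy}-3,5-dimethoxyphenoxy)benzene-1,3,5-triol, via 2-aryloxycyclohexane-1,3,5-trione 18 (not isolated)
Conditions: KHMDS (4 equiv), 18-crown-6, THF, high dilution, −78 to 50 °C; then degassed aq. HCl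
Reagents that add atoms: none
Why: Base removes the C4–H, the C2–H and finally the aryloxy-acidified C6–H; the C6 carbanion then adds to the C1 ester carbonyl and methoxide leaves, an intramolecular Claisen (Dieckmann-type) acylation giving trione 18, whose enolisation to the phloroglucinol trisphenoxide makes the closure irreversible. The closest known reactions are the base-mediated cyclisation of 3,5-dioxohexanoate esters to phloroglucinol and the Claisen closure of 3,5,7-triketo esters to acylphloroglucinols. Ring A closes through the C6–C1 bond in a 6-(enolendo)-exo-trig mode. No stereocentre is formed. The selectivity needed is C-acylation at C6 over O-acylation by the C5 enolate oxygen (lactonisation): full deprotonation places the highest charge density on C6, the aryloxy group brings that last deprotonation within reach of a silylamide, potassium with crown ether avoids the tight chelate that holds a lithium or magnesium polyenolate extended so the chain can fold, and high dilution suppresses intermolecular condensation. The ten aryl methyl ethers and the diaryl ethers are inert to the base.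

Step 10
Reactants: 19 pentamer with free ring A
Product: 20 target 2-(4-{2-[3,4-dihydroxy-5-(3,4,5-trihydroxyphenoxy)phenoxy]-3,4,5-trihydroxyphenoxy}-3,5-dihydroxyphenoxy)benzene-1,3,5-triol
Conditions: BBr3 (excess), CH2Cl2, −78 °C to rt, argon; then H2O, 0 °C
Reagents that add atoms: none
Why: Lewis acid ether cleavage with BBr3 removes all ten methyl groups by bromide attack on the boron-activated O–CH3, leaves diaryl ether C–O bonds untouched, and exclusion of air protects the pyrogallol units.

**Compound list**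

1 | 3,4,5-trimethoxyphenol | COc1cc(O)cc(OC)c1OC | starting material
2 | 3-bromo-4,5-dimethoxybenzaldehyde | COc1cc(C=O)cc(Br)c1OC | starting material
3 | 3,4-dimethoxy-5-(3,4,5-trimethoxyphenoxy)benzaldehyde | COc1cc(C=O)cc(Oc2cc(OC)c(OC)c(OC)c2)c1OC | intermediate
4 | 3,4-dimethoxy-5-(3,4,5-trimethoxyphenoxy)phenyl formate | COc1cc(OC=O)cc(Oc2cc(OC)c(OC)c(OC)c2)c1OC | intermediate
5 | 3,4-dimethoxy-5-(3,4,5-trimethoxyphenoxy)phenol | COc1cc(O)cc(Oc2cc(OC)c(OC)c(OC)c2)c1OC | intermediate
6 | 2-bromo-3,4,5-trimethoxybenzaldehyde | COc1cc(C=O)c(Br)c(OC)c1OC | starting material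
7 | 2-[3,4-dimethoxy-5-(3,4,5-trimethoxyphenoxy)phenoxy]-3,4,5-trimethoxybenzaldehyde | COc1cc(C=O)c(Oc2cc(OC)c(OC)c(Oc3cc(OC)c(OC)c(OC)c3)c2)c(OC)c1OC | intermediate
8 | 2-[3,4-dimethoxy-5-(3,4,5-trimethoxyphenoxy)phenoxy]-3,4,5-trimethoxyphenyl formate | COc1cc(OC=O)c(Oc2cc(OC)c(OC)c(Oc3cc(OC)c(OC)c(OC)c3)c2)c(OC)c1OC | intermediate
9 | 2-[3,4-dimethoxy-5-(3,4,5-trimethoxyphenoxy)phenoxy]-3,4,5-trimethoxyphenol | COc1cc(O)c(Oc2cc(OC)c(OC)c(Oc3cc(OC)c(OC)c(OC)c3)c2)c(OC)c1OC | intermediate
10 | 4-bromo-3,5-dimethoxybenzaldehyde | COc1cc(C=O)cc(OC)c1Br | starting material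
11 | 4-{2-[3,4-dimethoxy-5-(3,4,5-trimethoxyphenoxy)phenoxy]-3,4,5-trimethoxyphenoxy}-3,5-dimethoxybenzaldehyde | COc1cc(C=O)cc(OC)c1Oc1cc(OC)c(OC)c(OC)c1Oc1cc(OC)c(OC)c(Oc2cc(OC)c(OC)c(OC)c2)c1 | intermediate
12 | 4-{2-[3,4-dimethoxy-5-(3,4,5-trimethoxyphenoxy)phenoxy]-3,4,5-trimethoxyphenoxy}-3,5-dimethoxyphenyl formate | COc1cc(OC=O)cc(OC)c1Oc1cc(OC)c(OC)c(OC)c1Oc1cc(OC)c(OC)c(Oc2cc(OC)c(OC)c(OC)c2)c1 | intermediate
13 | 4-{2-[3,4-dimethoxy-5-(3,4,5-trimethoxyphenoxy)phenoxy]-3,4,5-trimethoxyphenoxy}-3,5-dimethoxyphenol | COc1cc(O)cc(OC)c1Oc1cc(OC)c(OC)c(OC)c1Oc1cc(OC)c(OC)c(Oc2cc(OC)c(OC)c(OC)c2)c1 | intermediate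
14 | 2-chloro-N-methoxy-N-methylacetamide | CON(C)C(=O)CCl | starting material
15 | 2-(4-{2-[3,4-dimethoxy-5-(3,4,5-trimethoxyphenoxy)phenoxy]-3,4,5-trimethoxyphenoxy}-3,5-dimethoxyphenoxy)-N-methoxy-N-methylacetamide | CON(C)C(=O)COc1cc(OC)c(Oc2cc(OC)c(OC)c(OC)c2Oc2cc(OC)c(OC)c(Oc3cc(OC)c(OC)c(OC)c3)c2)c(OC)c1 | intermediate
16 | methyl acetoacetate | CC(=O)CC(=O)OC | starting material
17 | methyl 6-(4-{2-[3,4-dimethoxy-5-(3,4,5-trimethoxyphenoxy)phenoxy]-3,4,5-trimethoxyphenoxy}-3,5-dimethoxyphenoxy)-3,5-dioxohexanoate | COC(=O)CC(=O)CC(=O)COc1cc(OC)c(Oc2cc(OC)c(OC)c(OC)c2Oc2cc(OC)c(OC)c(Oc3cc(OC)c(OC)c(OC)c3)c2)c(OC)c1 | intermediate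
18 | 2-(4-{2-[3,4-dimethoxy-5-(3,4,5-trimethoxyphenoxy)phenoxy]-3,4,5-trimethoxyphenoxy}-3,5-dimethoxyphenoxy)cyclohexane-1,3,5-trione | O=C1CC(=O)C(Oc2cc(OC)c(Oc3cc(OC)c(OC)c(OC)c3Oc3cc(OC)c(OC)c(Oc4cc(OC)c(OC)c(OC)c4)c3)c(OC)c2)C(=O)C1 | intermediate
19 | 2-(4-{2-[3,4-dimethoxy-5-(3,4,5-trimethoxyphenoxy)phenoxy]-3,4,5-trimethoxyphenoxy}-3,5-dimethoxyphenoxy)benzene-1,3,5-triol | Oc1cc(O)c(Oc2cc(OC)c(Oc3cc(OC)c(OC)c(OC)c3Oc3cc(OC)c(OC)c(Oc4cc(OC)c(OC)c(OC)c4)c3)c(OC)c2)c(O)c1 | intermediate
20 | 2-(4-{2-[3,4-dihydroxy-5-(3,4,5-trihydroxyphenoxy)phenoxy]-3,4,5-trihydroxyphenoxy}-3,5-dihydroxyphenoxy)benzene-1,3,5-triol (CNP0154768.0) | Oc1cc(O)c(Oc2cc(O)c(Oc3cc(O)c(O)c(O)c3Oc3cc(O)c(O)c(Oc4cc(O)c(O)c(O)c4)c3)c(O)c2)c(O)c1 | target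

**Step count**

Total steps: 10. Longest linear sequence: 10 steps (1 to 20).

**Steps most likely to fail**

Step 9. The ring closure through carbon may be outrun by lactonisation through the C5 enolate oxygen, the polyanion may fail to close and be returned on work-up, or chains may condense with each other. The fallback gives up the de novo construction of ring A and buys it instead. It sets out from phenol 13, which is coupled with 2-iodo-1,3,5-trimethoxybenzene under Ullmann conditions (CuI, picolinic acid, K3PO4, DMSO, 110 °C); the iodide is flanked by two methoxy groups but the phenol is unhindered. This should give the tridecamethyl ether of the target, the permethylated pentamer F1. Treatment of F1 with excess BBr3 (CH2Cl2, −78 °C to rt, argon) cleaves all thirteen methyl ethers and returns to the route at 20.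

Step 5. Copper-mediated C–O bond formation may stall because three ortho substituents flank the new ether, leaving protodebromination of the bromide as the main outcome. The fallback changes the bond-forming manifold from copper to palladium. It sets out from phenol 9, which is coupled with the same bromide 10 under Pd(OAc)2 and a bulky di-tert-butyl biaryl phosphine (tBuXPhos type) with K3PO4 in toluene at 100 °C; C–O reductive elimination from the aryl bearing the para-formyl group is promoted by ortho substitution on this ligand class. The fallback returns at aldehyde 11 and needs no further compound (none F0).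

Step 8. Proton transfer from the more acidic diketo ester, or enolisation of the α-aryloxy amide, may quench the dianion and stop conversion, and the free diketo ester may lactonise during acidic work-up. The fallback uses a masked acetoacetate. It sets out from Weinreb amide 15, which acylates the lithium dienolate of 2,2,6-trimethyl-4H-1,3-dioxin-4-one (LDA, THF, −78 °C) to give the keto-dioxinone F2. Heating F2 in toluene with excess methanol (110 °C) releases acetone by retro-hetero-Diels–Alder fragmentation, and the acylketene is trapped by methanol under neutral conditions; this returns to the route at diketo ester 17.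

**Further compounds**

F1 | step 9 | 2-(4-{2-[3,4-dimethoxy-5-(3,4,5-trimethoxyphenoxy)phenoxy]-3,4,5-trimethoxyphenoxy}-3,5-dimethoxyphenoxy)-1,3,5-trimethoxybenzene | COc1cc(OC)c(Oc2cc(OC)c(Oc3cc(OC)c(OC)c(OC)c3Oc3cc(OC)c(OC)c(Oc4cc(OC)c(OC)c(OC)c4)c3)c(OC)c2)c(OC)c1
F0 | step 5 | none | none
F2 | step 8 | 6-[3-(4-{2-[3,4-dimethoxy-5-(3,4,5-trimethoxyphenoxy)phenoxy]-3,4,5-trimethoxyphenoxy}-3,5-dimethoxyphenoxy)-2-oxopropyl]-2,2-dimethyl-4H-1,3-dioxin-4-one | CC1(C)OC(=O)C=C(CC(=O)COc2cc(OC)c(Oc3cc(OC)c(OC)c(OC)c3Oc3cc(OC)c(OC)c(Oc4cc(OC)c(OC)c(OC)c4)c3)c(OC)c2)O1
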